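## The problem

The target is a procyanidin trimer. An upper (−)-epicatechin 3-O-gallate is bonded through C4 to C8 of a middle (−)-epicatechin 3-O-gallate, whose C4 is bonded to C6 of a lower (+)-catechin. Both interflavan bonds are 4β (trans to the C3 oxygen), and the lower one goes to C6, against the normal preference of a 5,7-dioxygenated ring A for substitution at C8. Of the eight stereocentres, C2 and C3 of the middle and lower units can be bought with epicatechin and catechin, and middle C4 follows from middle C3 because nucleophiles add to a 2,3-cis flavan C4 cation trans to the 3-substituent. The upper unit is the open question: there C3 has to govern first C4 and then C2. The free molecule has eighteen phenolic hydroxyls, two aryl esters and two doubly benzylic C4–aryl bonds, so it tolerates neither oxidants nor base nor strong acid; all phenols therefore stay benzyl ethers until a final hydrogenolysis and the esters go on late. The enabling feature lies in the upper unit: C2 is a benzylic carbon para to O4' of ring B, so oxidation of a free 4'-phenol turns C2 into the electrophilic end of a p-quinone methide six atoms away from the phenolic oxygen on C8a of ring A, and O1–C2 can be closed last and intramolecularly. Read backwards, ring B, C2, C3 and C4 of that unit are the aryl group, Cβ, Cα and carboxyl carbon of an aromatic α-amino acid.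

## Retrosynthesis

**Protecting groups and esters.** The last operation should only remove groups, so 32 is traced to 31, in which every phenol and the lower 3-hydroxyl are benzyl ethers and C8 of the lower unit carries a bromine atom; one hydrogenolysis cuts nineteen O–CH2Ph bonds and the C–Br bond. The two ester C–O bonds are cut next (31 to diol 29 and two equivalents of acid chloride 30). Gallates would not survive the organolithium and fluoride steps, and at this late point the only free hydroxyls are the two to be esterified. The forward reaction must acylate two hindered axial alcohols completely.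

**Ring C of the upper unit (key cut).** 29 comes from 28 by desilylation, 28 from phenol 27 by benzylation, and in 27 the bond O1–C2 is cut. Cutting C4–C8 instead leads to the usual cationic coupling of two flavans, which is kept in reserve; cutting O1–C8a would need a metal-mediated aryl etherification next to two stereocentres. The O1–C2 cut is preferred because the group it needs, the 4'-phenol, belongs to the target, and because it removes a ring and a stereocentre at once. The precursor 25 is an open-chain 1,1,3-triarylpropan-2-ol silyl ether whose C2 is a plain CH2 group. The forward step must oxidise one phenol out of two, close a six-membered ring and place ring B cis to O3.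

**Ring A of the upper unit.** 25 is unmasked from allyl ether 24, and 24 is cut at C4–C4a into benzylic alcohol 22 and the symmetrical phenol 23. This cut keeps C3 and C4 joined as in the amino acid. It also lets ring A enter without any protecting-group work: whichever ortho carbon of 23 reacts, the free hydroxyl ends up on C8a, where the closure needs it. 22 lacks ring A entirely. The forward Friedel–Crafts reaction must find the carbon ortho to the hydroxyl and must set C4 under the influence of C3.

**The upper interflavan bond.** 22 is cut at C4–C8 into aldehyde 10 and aryllithium 21, made from iodide 20. A carbonyl addition is chosen over a second Friedel–Crafts reaction because it fixes the site on the middle unit beyond doubt and leaves cation chemistry for the one step where it sets a stereocentre; the carbinol configuration is irrelevant. The fragments are now a three-carbon aldehyde with one stereocentre and a flavan dimer. The forward step needs iodine–lithium exchange beside an aryl bromide.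

**The lower interflavan bond.** After removal of the silyl group (20 to 19) the bond from C4 of the epicatechin unit to C6 of the catechin unit is cut, giving electrophile 14 and nucleophile 18. This bond is made first, between monomers. Made last, it would require oxidation at C4 of a dimer that has a second doubly benzylic C4–H and free C6 and C8 positions on its upper ring A, and these would outrun the deliberately deactivated nucleophile. Both partners carry a halogen at C8: bromine on 18 forces attack through C6, iodine on 14 stops self-condensation and later serves as the metalation handle. 14 goes back through 13 and 12 to (−)-epicatechin 11, and 18 through 17 and 16 to (+)-catechin 15. Four stereocentres are thus bought and a fifth (middle C4) follows from them; the forward coupling must be 3,4-trans.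

**The three-carbon aldehyde.** 10 is the reduced form of silyloxy ester 9; its aryl group, CH2, CH–O and carbonyl carbon are ring B, C2, C3 and C4 of the upper unit. An amino acid that already carried both ring B oxygens would give no way to tell O3' from O4', and the closure needs O4' free while O3' stays protected. L-Tyrosine 1, with O4' only, is therefore the source. Diazotisation with retention gives 2, and esterification gives 3. The C3'–O bond is cut in the sense 8 from 7, 7 from 5 by Baeyer–Villiger oxidation, 5 from 4 by allylation, and 4 from 3 by ortho-formylation, so the second oxygen arrives after O4' is capped with allyl and is benzylated on its own.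

## Roads not taken

**Alternative 1:** The cut runs through ring C of the middle unit: C4–C4a, C3–C4 and O1–C2 are broken together. This divides the target into three pieces: the upper unit ending in a free phenol, A2; the lower unit as its 6-carbaldehyde, A3; and the (Z)-enol gallate A4. Forward, A2 and A3 are condensed on an arylboronic acid template to a reactive heterodiene (oxygen on C8a, exocyclic C4), which adds A4 in a [4+2] sense. The product A1 is the same compound as 31 of the chosen route.
- Merits: the whole skeleton and both gallates are assembled in one step. The (Z) geometry of A4 becomes 2,3-cis, the electron-rich styrene polarisation joins C3 to C4 and O1 to the benzylic C2, and the 4→6 link is decided by where the formyl group sits in A3.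
- Weak points: three stereocentres (C2, C3, C4) arise in an intermolecular step whose only controllers are remote stereocentres on two bulky flavan substituents, so neither the face nor the endo/exo mode (which decides 3,4-trans) is secured. The heterodiene is generated thermally beside the labile C4–aryl bond of A2. A2 itself needs the same C4 arylation of an upper unit that the chosen plan performs.
- Comparison: in step count and convergence this road is clearly better and it reaches 31 directly. The chosen plan sets against it that each stereocentre is formed either by a reaction of known sense or inside a six-membered transition state, one at a time, each with a known-chemistry detour.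

**Alternative 2:** The cut goes through aromatic ring A of the middle unit (C8–C8a and C6–C7). The substrate is the alkynyl flavan A6, an upper unit that carries a triisopropylsiloxyethynyl group at C4. A6 is heated with cyclobutenone A7. Ring opening of A7, addition to the alkyne of A6, a second ring opening and 6π closure give phenol A5, whose new ring carries a free hydroxyl, a silyl ether and a benzyl ether.
- Merits: upper C4 is fixed beforehand in A6, on a real flavan, by trans addition of a small alkynyl group, the best-secured way to set that centre. The attachment site on the new ring of A5 is fixed by construction and its three oxygens emerge differentiated.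
- Weak points: only ring A is made. Ring C of the middle unit with C2, C3 and ring B, then C4 and the whole lower unit, remain to be built on a hindered, fully substituted arene. This is a de novo flavan synthesis with three more stereocentres, after a thermal step on the ynol ether A6 at a sensitive benzylic carbon.
- Comparison: this road is superior in certainty at upper C4, which the chosen plan must earn in an open-chain Friedel–Crafts step (step 18). The chosen plan sets against it that the middle unit is bought with ring C and two stereocentres intact, so construction effort goes into one ring only.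

**Alternative 3:** The cut is C4–C4a of the lower unit. Precursor A9 carries, on C4 of the middle unit, a symmetrical bis(benzyloxy)phenyl ether ring attached para to an oxygen that bears an open C2–C3–C4 chain ending in an epoxide. A mild Lewis acid opens the epoxide, one of the two equivalent ortho carbons attacks the CH2 terminus, ring C closes and the C3 hydroxyl is freed, giving A8.
- Merits: the 4→6 problem is solved most elegantly. Para attack on a symmetrical ring is the only possibility, either ortho carbon gives the same chroman, no halogen cap is needed, and the lower 3-hydroxyl appears alone and free.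
- Weak points: the lower unit is no longer bought; A9 needs its own synthesis of an aryl ether at a benzylic stereocentre and of a defined epoxide. The closure must take the primary epoxide carbon in competition with five-ring formation at the internal one. The Lewis acid threatens the benzylic C2–O bond and both C4–aryl bonds. A8 has no gallates and the upper half is not addressed.
- Comparison: this road is better in regiocontrol of the lower link, because it avoids the deactivated, capped nucleophile that is the weakness of step 15. The chosen plan sets against it the use of catechin itself with C2 and C3 given, and a cap that is lost in the final hydrogenolysis at no extra step.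

Key step: step 20

Assumption: 3,5-bis(benzyloxy)phenol 23 and 3,4,5-tris(benzyloxy)benzoyl chloride 30 are treated as purchased compounds.

## Route

Step 1
Reactants: 1 L-tyrosine
Product: 2 (S)-2-hydroxy-3-(4-hydroxyphenyl)propanoic acid
Conditions: NaNO2, 1 M H2SO4, H2O, 0 °C → rt
Reagents that add atoms: water, O
Why: Diazotisation of an α-amino acid; the carboxylate displaces N2 to an α-lactone that water opens, two inversions, so the (S) configuration is retained at the carbon that becomes C3.

Step 2
Reactants: 2 (S)-2-hydroxy-3-(4-hydroxyphenyl)propanoic acid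
Product: 3 methyl (S)-2-hydroxy-3-(4-hydroxyphenyl)propanoate
Conditions: MeOH, H2SO4 (cat.), reflux
Reagents that add atoms: methanol, CO
Why: Fischer esterification; the phenol and the secondary alcohol are not touched and the stereocentre is not involved.

Step 3
Reactants: 3 methyl (S)-2-hydroxy-3-(4-hydroxyphenyl)propanoate
Product: 4 methyl (S)-3-(3-formyl-4-hydroxyphenyl)-2-hydroxypropanoate
Conditions: MgCl2, Et3N, (CH2O)n, MeCN, reflux
Reagents that add atoms: formaldehyde (as paraformaldehyde), C=O
Why: Magnesium-mediated ortho-formylation of a phenol (Casnati–Skattebøl); the magnesium phenoxide directs formaldehyde to the free ortho position and a second formaldehyde accepts the hydride, so only C3' is functionalised.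

Step 4
Reactants: 4 methyl (S)-3-(3-formyl-4-hydroxyphenyl)-2-hydroxypropanoate
Product: 5 methyl (S)-3-[4-(allyloxy)-3-formylphenyl]-2-hydroxypropanoate
Conditions: allyl bromide, K2CO3, DMF, rt
Reagents that add atoms: allyl bromide, C=CCBr
Why: Williamson etherification; carbonate deprotonates only the acidic salicylaldehyde-type phenol, and allyl is later removable by zerovalent palladium without touching benzyl or silyl ethers.

Step 5
Reactants: 5 methyl (S)-3-[4-(allyloxy)-3-formylphenyl]-2-hydroxypropanoate
Product: 7 methyl (S)-3-[4-(allyloxy)-3-hydroxyphenyl]-2-hydroxypropanoate, via aryl formate 6 (not isolated)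
Conditions: mCPBA, CH2Cl2, 0 °C → rt; then K2CO3 (cat.), MeOH, 0 °C
Reagents that add atoms: mCPBA, OOC(=O)c1cccc(Cl)c1
Why: Baeyer–Villiger (Dakin-type) oxidation of an electron-rich benzaldehyde; the aryl group migrates to give formate 6, which mild methanolysis cleaves to the phenol that becomes O3', while the terminal allyl double bond epoxidises far more slowly.

Step 6
Reactants: 7 methyl (S)-3-[4-(allyloxy)-3-hydroxyphenyl]-2-hydroxypropanoate
Product: 8 methyl (S)-3-[4-(allyloxy)-3-(benzyloxy)phenyl]-2-hydroxypropanoate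
Conditions: BnBr, K2CO3, DMF, rt
Reagents that add atoms: benzyl bromide, BrCc1ccccc1
Why: Williamson etherification of the only phenol; O3' now carries the benzyl group that lasts to the end and O4' the allyl group, which is the differentiation the quinone methide step needs.

Step 7
Reactants: 8 methyl (S)-3-[4-(allyloxy)-3-(benzyloxy)phenyl]-2-hydroxypropanoate
Product: 9 methyl (S)-3-[4-(allyloxy)-3-(benzyloxy)phenyl]-2-[(tert-butyldimethylsilyl)oxy]propanoate
Conditions: TBSCl, imidazole, DMF, rt
Reagents that add atoms: tert-butyldimethylsilyl chloride, CC(C)(C)[Si](C)(C)Cl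
Why: Standard silylation of a secondary alcohol; the bulky silyl ether stays on O3 through the ring closure, where its size is used.

Step 8
Reactants: 9 methyl (S)-3-[4-(allyloxy)-3-(benzyloxy)phenyl]-2-[(tert-butyldimethylsilyl)oxy]propanoate
Product: 10 (S)-3-[4-(allyloxy)-3-(benzyloxy)phenyl]-2-[(tert-butyldimethylsilyl)oxy]propanal
Conditions: i-Bu2AlH, CH2Cl2, −78 °C; aq KNaC4H4O6 (Rochelle salt)
Reagents that add atoms: none
Why: Partial reduction of an ester through the aluminium hemiacetal, which is stable at −78 °C; α-silyloxy aldehydes of this type keep their configuration when used directly.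

Step 9
Reactants: 11 (−)-epicatechin
Product: 12 5,7,3',4'-tetra-O-benzyl-(−)-epicatechin
Conditions: BnBr, K2CO3, DMF, 0 °C → rt
Reagents that add atoms: benzyl bromide, BrCc1ccccc1
Why: Williamson benzylation of the four phenols under carbonate, which leaves the secondary 3-hydroxyl free.

Step 10
Reactants: 12 5,7,3',4'-tetra-O-benzyl-(−)-epicatechin
Product: 13 4β-(2-ethoxyethoxy)-5,7,3',4'-tetra-O-benzyl-(−)-epicatechin (3,4-trans)
Conditions: DDQ, 2-ethoxyethanol, CH2Cl2, rt
Reagents that add atoms: 2-ethoxyethanol, CCOCCO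
Why: DDQ oxidation at C4 of a 5,7-dialkoxyflavan (hydride abstraction to the cation stabilised by ring A) with capture by the alcohol trans to the 3-hydroxyl; an established way to flavan C4 electrophiles.

Step 11
Reactants: 13 4β-(2-ethoxyethoxy)-5,7,3',4'-tetra-O-benzyl-(−)-epicatechin
Product: 14 8-iodo-4β-(2-ethoxyethoxy)-5,7,3',4'-tetra-O-benzyl-(−)-epicatechin
Conditions: NIS, CH2Cl2, −20 → 0 °C
Reagents that add atoms: N-iodosuccinimide, O=C1CCC(=O)N1I
Why: Electrophilic aromatic iodination; C8 is the most reactive position of the 5,7-dibenzyloxy ring A, as in the known C8 brominations, and the iodine both blocks C8 against self-condensation and marks it for metalation in step 17.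

Step 12
Reactants: 15 (+)-catechin
Product: 16 5,7,3',4'-tetra-O-benzyl-(+)-catechin
Conditions: BnBr, K2CO3, DMF, 0 °C → rt
Reagents that add atoms: benzyl bromide, BrCc1ccccc1
Why: Williamson benzylation of the four phenols, as in step 9.

Step 13
Reactants: 16 5,7,3',4'-tetra-O-benzyl-(+)-catechin
Product: 17 3,5,7,3',4'-penta-O-benzyl-(+)-catechin
Conditions: NaH, BnBr, DMF, 0 °C → rt
Reagents that add atoms: benzyl bromide, BrCc1ccccc1
Why: Williamson etherification of the 3-alkoxide, so that the lower hydroxyl is not acylated in step 23 and is freed only at the end.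

Step 14
Reactants: 17 3,5,7,3',4'-penta-O-benzyl-(+)-catechin
Product: 18 8-bromo-3,5,7,3',4'-penta-O-benzyl-(+)-catechin
Conditions: NBS, CH2Cl2, −78 → 0 °C
Reagents that add atoms: N-bromosuccinimide, O=C1CCC(=O)N1Br
Why: Electrophilic bromination at C8, the most reactive ring A position; the bromine blocks C8 so that step 15 must go through C6, and it is removed in the last step.

Step 15
Reactants: 14 8-iodo-4β-(2-ethoxyethoxy)-5,7,3',4'-tetra-O-benzyl-(−)-epicatechin; 18 8-bromo-3,5,7,3',4'-penta-O-benzyl-(+)-catechin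
Product: 19 8-iodo-5,7,3',4'-tetra-O-benzylepicatechin-(4β→6)-8-bromo-3,5,7,3',4'-penta-O-benzylcatechin (3-hydroxyl of the epicatechin unit free)
Conditions: 18 (3 equiv), TMSOTf (cat.), CH2Cl2, −78 → −40 °C
Reagents that add atoms: none
Why: Lewis-acid-mediated formation of the flavan C4 cation and Friedel–Crafts attack by the only free ring A carbon of 18 (C6) on the face trans to the C3 oxygen of the 2,3-cis electrophile, giving the 4β bond; halogen caps on both partners exclude C8 attack and limit self-condensation of 14.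

Step 16
Reactants: 19 8-iodo-5,7,3',4'-tetra-O-benzylepicatechin-(4β→6)-8-bromo-3,5,7,3',4'-penta-O-benzylcatechin
Product: 20 3-O-(tert-butyldimethylsilyl) ether of 19 (silyl group on the epicatechin unit)
Conditions: TBSOTf, 2,6-lutidine, CH2Cl2, 0 °C → rt
Reagents that add atoms: tert-butyldimethylsilyl triflate, CC(C)(C)[Si](C)(C)OS(=O)(=O)C(F)(F)F
Why: Silylation of a hindered axial secondary alcohol with the silyl triflate; needed before metalation and chosen to match the silyl ether of the upper chain so that both fall together in step 22.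

Step 17
Reactants: 20 3-O-silyl iodide dimer; 10 (S)-3-[4-(allyloxy)-3-(benzyloxy)phenyl]-2-[(tert-butyldimethylsilyl)oxy]propanal
Product: 22 (2S)-3-[4-(allyloxy)-3-(benzyloxy)phenyl]-2-[(tert-butyldimethylsilyl)oxy]-1-(D)propan-1-ol as both C1 epimers (D = residue of 20 bonded through C8 of its epicatechin unit in place of iodine), via aryllithium 21 (not isolated)
Conditions: n-BuLi (1.05 equiv), THF, −78 °C; then 10, −78 °C; H2O
Reagents that add atoms: none
Why: Iodine–lithium exchange, far faster than bromine–lithium exchange at −78 °C with one equivalent of n-BuLi, then 1,2-addition of the aryllithium to the aldehyde; the new carbinol configuration is irrelevant because this carbon is ionised in step 18, and C3 is not touched.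

Step 18
Reactants: 22 carbinol (both C1 epimers); 23 3,5-bis(benzyloxy)phenol
Product: 24 2-[(2S)-3-[4-(allyloxy)-3-(benzyloxy)phenyl]-2-[(tert-butyldimethylsilyl)oxy]-1-(D)propyl]-3,5-bis(benzyloxy)phenol (C1 of the propyl chain, the future C4, configured so that D is trans to O3 after ring closure)
Conditions: 23 (4 equiv), TMSOTf (0.2 equiv), 4 Å MS, CH2Cl2, −78 → −40 °C
Reagents that add atoms: none
Why: Friedel–Crafts alkylation of a phenol by a benzylic cation (SN1): ionisation gives the C4 cation stabilised by the three oxygens of the adjoining ring A, with C3–H eclipsing the aryl plane to avoid allylic 1,3-strain, and 23 attacks through its carbon ortho to OH on the face anti to the silyloxy group (Felkin–Anh sense), which should set C4 as required; ortho attack of allylic and benzylic cations on 3,5-dialkoxyphenols is known.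

Step 19
Reactants: 24 allyl ether
Product: 25 2-[(2S)-3-[3-(benzyloxy)-4-hydroxyphenyl]-2-[(tert-butyldimethylsilyl)oxy]-1-(D)propyl]-3,5-bis(benzyloxy)phenol (1,1,3-triarylpropan-2-ol silyl ether with both phenols free)
Conditions: Pd(PPh3)4 (5 mol %), morpholine, THF, rt
Reagents that add atoms: none
Why: Palladium-catalysed deallylation (Tsuji–Trost type) with morpholine as allyl acceptor; zerovalent palladium inserts into the allyl–oxygen bond at room temperature but not into the hindered, electron-rich aryl bromide, and benzyl and silyl ethers stay.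

Step 20
Reactants: 25 bis-phenol
Product: 27 [5,7,3'-tri-O-benzyl-3-O-TBS-epicatechin]-(4β→8)-[5,7,3',4'-tetra-O-benzyl-3-O-TBS-epicatechin]-(4β→6)-[8-bromo-penta-O-benzylcatechin] with the 4'-hydroxyl of the upper unit free, via p-quinone methide 26 (not isolated)
Conditions: Ag2O (3 equiv), CH2Cl2 (high dilution), rt, dark
Reagents that add atoms: none
Why: Ag2O, an oxide of monovalent silver, removes two electrons and two protons (O4'–H and one C2–H) from the guaiacol-type ring B phenol, the most easily oxidised phenol in 25, and gives p-quinone methide 26 with C2 trigonal. The phenolic oxygen on C8a of ring A then adds to C2 in a 1,6-conjugate (oxa-Michael) addition that restores aromatic ring B and closes ring C through O1–C2; the closure is 6-exo-trig, since the attacked C2=C1' bond lies outside the new ring. The closest known reactions are the oxidative cyclisation of 1-(2-hydroxyaryl)-3-(4-hydroxyaryl)propanes to flavans through ring B quinone methides and the C2 epimerisation of flavan-3-ols, which runs through the same intermediate. C2 is the only new stereocentre and is controlled by C3 and C4: allylic strain with the 5-benzyloxy group holds the C4 aryl group pseudo-axial in the chair-like transition state, the trans silyloxy group on C3 is then axial too, and the quinone methide ring takes the equatorial site at C2, which is the face cis to O3; the other face would place it 1,3-diaxial to the C4 aryl group. Because 27 keeps the free 4'-phenol, the closure can reopen through 26, and the same argument makes the 2,3-cis isomer the thermodynamic product as well. The step needs selectivity between two phenols, and the substrate provides it: ring A has only meta oxygens and its benzylic C4–H lies in the ring plane, so it cannot give a quinone methide, whereas ring B has an ortho alkoxy group, a para CH2 and freely rotating C2–H bonds. High dilution keeps intermolecular phenoxyl coupling below the intramolecular capture.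

Step 21
Reactants: 27 upper-unit 4'-phenol
Product: 28 [5,7,3',4'-tetra-O-benzyl-3-O-TBS-epicatechin]-(4β→8)-[5,7,3',4'-tetra-O-benzyl-3-O-TBS-epicatechin]-(4β→6)-[8-bromo-penta-O-benzylcatechin]
Conditions: BnBr, K2CO3, DMF, rt
Reagents that add atoms: benzyl bromide, BrCc1ccccc1
Why: Williamson etherification of the only phenol left; after it step 23 can acylate only the two secondary hydroxyls, and C2 can no longer reopen through the quinone methide.

Step 22
Reactants: 28 bis-silyl ether
Product: 29 [5,7,3',4'-tetra-O-benzylepicatechin]-(4β→8)-[5,7,3',4'-tetra-O-benzylepicatechin]-(4β→6)-[8-bromo-penta-O-benzylcatechin] (3-hydroxyls of the upper and middle units free)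
Conditions: TBAF, THF, rt → 50 °C
Reagents that add atoms: none
Why: Fluoride-induced cleavage of the two secondary silyl ethers; benzyl ethers and the aryl bromide are inert.

Step 23
Reactants: 29 diol; 30 3,4,5-tris(benzyloxy)benzoyl chloride (two equivalents enter the product, one on each 3-hydroxyl)
Product: 31 bis[3-O-(3,4,5-tri-O-benzylgalloyl)] ester of 29 (upper and middle units)
Conditions: 30 (4 equiv), DMAP, Et3N, CH2Cl2, rt → 40 °C
Reagents that add atoms: 3,4,5-tris(benzyloxy)benzoyl chloride (compound 30, the second equivalent), O=C(Cl)c1cc(OCc2ccccc2)c(OCc2ccccc2)c(OCc2ccccc2)c1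
Why: DMAP-catalysed acylation of both secondary hydroxyls by the acid chloride, one molecule of 30 per hydroxyl; both hydroxyls are axial and flanked by a C4 aryl group, so excess reagent and gentle warming are planned, as in known 3-O-galloylations of 4-arylflavan-3-ols.

Step 24
Reactants: 31 perbenzylated bromo trimer bis-gallate
Product: 32 (−)-epicatechin 3-O-gallate-(4β→8)-(−)-epicatechin 3-O-gallate-(4β→6)-(+)-catechin
Conditions: H2 (1 atm), Pd(OH)2/C, Et3N (1.5 equiv), THF/MeOH/H2O, rt
Reagents that add atoms: none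
Why: Hydrogenolysis of nineteen benzyl ethers and of the C8–Br bond over Pd(OH)2/C; the gallate esters and all stereocentres are unaffected, and Et3N takes up the HBr so that the acid-labile interflavan bonds are not exposed to acid.

## Compound list

1 | L-tyrosine | N[C@@H](Cc1ccc(O)cc1)C(O)=O | starting material
2 | (S)-2-hydroxy-3-(4-hydroxyphenyl)propanoic acid | O[C@@H](Cc1ccc(O)cc1)C(O)=O | intermediate
3 | methyl (S)-2-hydroxy-3-(4-hydroxyphenyl)propanoate | O[C@@H](Cc1ccc(O)cc1)C(=O)OC | intermediate
4 | methyl (S)-3-(3-formyl-4-hydroxyphenyl)-2-hydroxypropanoate | O[C@@H](Cc1ccc(O)c(C=O)c1)C(=O)OC | intermediate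
5 | methyl (S)-3-[4-(allyloxy)-3-formylphenyl]-2-hydroxypropanoate | O[C@@H](Cc1ccc(OCC=C)c(C=O)c1)C(=O)OC | intermediate
6 | methyl (S)-3-[4-(allyloxy)-3-(formyloxy)phenyl]-2-hydroxypropanoate (not isolated) | O[C@@H](Cc1ccc(OCC=C)c(OC=O)c1)C(=O)OC | intermediate
7 | methyl (S)-3-[4-(allyloxy)-3-hydroxyphenyl]-2-hydroxypropanoate | O[C@@H](Cc1ccc(OCC=C)c(O)c1)C(=O)OC | intermediate
8 | methyl (S)-3-[4-(allyloxy)-3-(benzyloxy)phenyl]-2-hydroxypropanoate | O[C@@H](Cc1ccc(OCC=C)c(OCc2ccccc2)c1)C(=O)OC | intermediate
9 | methyl (S)-3-[4-(allyloxy)-3-(benzyloxy)phenyl]-2-[(tert-butyldimethylsilyl)oxy]propanoate | CC(C)(C)[Si](C)(C)O[C@@H](Cc1ccc(OCC=C)c(OCc2ccccc2)c1)C(=O)OC | intermediate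
10 | (S)-3-[4-(allyloxy)-3-(benzyloxy)phenyl]-2-[(tert-butyldimethylsilyl)oxy]propanal | CC(C)(C)[Si](C)(C)O[C@@H](Cc1ccc(OCC=C)c(OCc2ccccc2)c1)C=O | intermediate
11 | (−)-epicatechin | O[C@@H]1Cc2c(O)cc(O)cc2O[C@@H]1c1ccc(O)c(O)c1 | starting material
12 | 5,7,3',4'-tetra-O-benzyl-(−)-epicatechin | O[C@@H]1Cc2c(OCc9ccccc9)cc(OCc9ccccc9)cc2O[C@@H]1c7ccc(OCc9ccccc9)c(OCc9ccccc9)c7 | intermediate
13 | 4β-(2-ethoxyethoxy)-5,7,3',4'-tetra-O-benzyl-(−)-epicatechin (3,4-trans) | O[C@@H]1[C@@H](OCCOCC)c2c(OCc9ccccc9)cc(OCc9ccccc9)cc2O[C@@H]1c7ccc(OCc9ccccc9)c(OCc9ccccc9)c7 | intermediate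
14 | 8-iodo-4β-(2-ethoxyethoxy)-5,7,3',4'-tetra-O-benzyl-(−)-epicatechin | O[C@@H]1[C@@H](OCCOCC)c2c(OCc9ccccc9)cc(OCc9ccccc9)c(I)c2O[C@@H]1c7ccc(OCc9ccccc9)c(OCc9ccccc9)c7 | intermediate
15 | (+)-catechin | O[C@H]1Cc2c(O)cc(O)cc2O[C@@H]1c1ccc(O)c(O)c1 | starting material
16 | 5,7,3',4'-tetra-O-benzyl-(+)-catechin | O[C@H]1Cc2c(OCc9ccccc9)cc(OCc9ccccc9)cc2O[C@@H]1c7ccc(OCc9ccccc9)c(OCc9ccccc9)c7 | intermediate
17 | 3,5,7,3',4'-penta-O-benzyl-(+)-catechin | c9ccccc9CO[C@H]1Cc2c(OCc9ccccc9)cc(OCc9ccccc9)cc2O[C@@H]1c7ccc(OCc9ccccc9)c(OCc9ccccc9)c7 | intermediate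
18 | 8-bromo-3,5,7,3',4'-penta-O-benzyl-(+)-catechin | c9ccccc9CO[C@H]1Cc2c(OCc9ccccc9)cc(OCc9ccccc9)c(Br)c2O[C@@H]1c7ccc(OCc9ccccc9)c(OCc9ccccc9)c7 | intermediate
19 | 8-iodo-5,7,3',4'-tetra-O-benzylepicatechin-(4β→6)-8-bromo-3,5,7,3',4'-penta-O-benzylcatechin | Ic2c(OCc9ccccc9)cc(OCc9ccccc9)c3c2O[C@H](c7ccc(OCc9ccccc9)c(OCc9ccccc9)c7)[C@H](O)[C@H]3c4c(OCc9ccccc9)c(Br)c5c(c4OCc9ccccc9)C[C@H](OCc9ccccc9)[C@@H](c7ccc(OCc9ccccc9)c(OCc9ccccc9)c7)O5 | intermediate
20 | 3-O-(tert-butyldimethylsilyl) ether of 19 (on the epicatechin unit) | Ic2c(OCc9ccccc9)cc(OCc9ccccc9)c3c2O[C@H](c7ccc(OCc9ccccc9)c(OCc9ccccc9)c7)[C@H](O[Si](C)(C)C(C)(C)C)[C@H]3c4c(OCc9ccccc9)c(Br)c5c(c4OCc9ccccc9)C[C@H](OCc9ccccc9)[C@@H](c7ccc(OCc9ccccc9)c(OCc9ccccc9)c7)O5 | intermediate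
21 | 8-lithio compound from 20 (not isolated) | [Li]c2c(OCc9ccccc9)cc(OCc9ccccc9)c3c2O[C@H](c7ccc(OCc9ccccc9)c(OCc9ccccc9)c7)[C@H](O[Si](C)(C)C(C)(C)C)[C@H]3c4c(OCc9ccccc9)c(Br)c5c(c4OCc9ccccc9)C[C@H](OCc9ccccc9)[C@@H](c7ccc(OCc9ccccc9)c(OCc9ccccc9)c7)O5 | intermediate
22 | (2S)-3-[4-(allyloxy)-3-(benzyloxy)phenyl]-2-[(tert-butyldimethylsilyl)oxy]-1-(D)propan-1-ol, both C1 epimers; D = residue of 20 bonded through C8 of its epicatechin unit | CC(C)(C)[Si](C)(C)O[C@@H](Cc7ccc(OCC=C)c(OCc9ccccc9)c7)C(O)c2c(OCc9ccccc9)cc(OCc9ccccc9)c3c2O[C@H](c7ccc(OCc9ccccc9)c(OCc9ccccc9)c7)[C@H](O[Si](C)(C)C(C)(C)C)[C@H]3c4c(OCc9ccccc9)c(Br)c5c(c4OCc9ccccc9)C[C@H](OCc9ccccc9)[C@@H](c7ccc(OCc9ccccc9)c(OCc9ccccc9)c7)O5 | intermediate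
23 | 3,5-bis(benzyloxy)phenol | Oc1cc(OCc2ccccc2)cc(OCc2ccccc2)c1 | starting material
24 | 2-[(2S)-3-[4-(allyloxy)-3-(benzyloxy)phenyl]-2-[(tert-butyldimethylsilyl)oxy]-1-(D)propyl]-3,5-bis(benzyloxy)phenol, C1 as in the SMILES (D trans to O3 after closure) | CC(C)(C)[Si](C)(C)O[C@@H](Cc7ccc(OCC=C)c(OCc9ccccc9)c7)[C@@H](c2c(OCc9ccccc9)cc(OCc9ccccc9)c3c2O[C@H](c7ccc(OCc9ccccc9)c(OCc9ccccc9)c7)[C@H](O[Si](C)(C)C(C)(C)C)[C@H]3c4c(OCc9ccccc9)c(Br)c5c(c4OCc9ccccc9)C[C@H](OCc9ccccc9)[C@@H](c7ccc(OCc9ccccc9)c(OCc9ccccc9)c7)O5)c6c(OCc9ccccc9)cc(OCc9ccccc9)cc6O | intermediate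
25 | 2-[(2S)-3-[3-(benzyloxy)-4-hydroxyphenyl]-2-[(tert-butyldimethylsilyl)oxy]-1-(D)propyl]-3,5-bis(benzyloxy)phenol (precursor of the key step) | CC(C)(C)[Si](C)(C)O[C@@H](Cc7ccc(O)c(OCc9ccccc9)c7)[C@@H](c2c(OCc9ccccc9)cc(OCc9ccccc9)c3c2O[C@H](c7ccc(OCc9ccccc9)c(OCc9ccccc9)c7)[C@H](O[Si](C)(C)C(C)(C)C)[C@H]3c4c(OCc9ccccc9)c(Br)c5c(c4OCc9ccccc9)C[C@H](OCc9ccccc9)[C@@H](c7ccc(OCc9ccccc9)c(OCc9ccccc9)c7)O5)c6c(OCc9ccccc9)cc(OCc9ccccc9)cc6O | intermediate
26 | p-quinone methide of 25 (C2=C1', ring B as 2-benzyloxycyclohexa-2,5-dienone; not isolated) | CC(C)(C)[Si](C)(C)O[C@@H](C=C7C=CC(=O)C(OCc9ccccc9)=C7)[C@@H](c2c(OCc9ccccc9)cc(OCc9ccccc9)c3c2O[C@H](c7ccc(OCc9ccccc9)c(OCc9ccccc9)c7)[C@H](O[Si](C)(C)C(C)(C)C)[C@H]3c4c(OCc9ccccc9)c(Br)c5c(c4OCc9ccccc9)C[C@H](OCc9ccccc9)[C@@H](c7ccc(OCc9ccccc9)c(OCc9ccccc9)c7)O5)c6c(OCc9ccccc9)cc(OCc9ccccc9)cc6O | intermediate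
27 | [5,7,3'-tri-O-benzyl-3-O-TBS-epicatechin]-(4β→8)-[5,7,3',4'-tetra-O-benzyl-3-O-TBS-epicatechin]-(4β→6)-[8-bromo-penta-O-benzylcatechin], upper 4'-OH free (product of the key step) | CC(C)(C)[Si](C)(C)O[C@@H]1[C@@H](c2c(OCc9ccccc9)cc(OCc9ccccc9)c3c2O[C@H](c7ccc(OCc9ccccc9)c(OCc9ccccc9)c7)[C@H](O[Si](C)(C)C(C)(C)C)[C@H]3c4c(OCc9ccccc9)c(Br)c5c(c4OCc9ccccc9)C[C@H](OCc9ccccc9)[C@@H](c7ccc(OCc9ccccc9)c(OCc9ccccc9)c7)O5)c6c(OCc9ccccc9)cc(OCc9ccccc9)cc6O[C@@H]1c7ccc(O)c(OCc9ccccc9)c7 | intermediate
28 | [5,7,3',4'-tetra-O-benzyl-3-O-TBS-epicatechin]-(4β→8)-[5,7,3',4'-tetra-O-benzyl-3-O-TBS-epicatechin]-(4β→6)-[8-bromo-penta-O-benzylcatechin] | CC(C)(C)[Si](C)(C)O[C@@H]1[C@@H](c2c(OCc9ccccc9)cc(OCc9ccccc9)c3c2O[C@H](c7ccc(OCc9ccccc9)c(OCc9ccccc9)c7)[C@H](O[Si](C)(C)C(C)(C)C)[C@H]3c4c(OCc9ccccc9)c(Br)c5c(c4OCc9ccccc9)C[C@H](OCc9ccccc9)[C@@H](c7ccc(OCc9ccccc9)c(OCc9ccccc9)c7)O5)c6c(OCc9ccccc9)cc(OCc9ccccc9)cc6O[C@@H]1c7ccc(OCc9ccccc9)c(OCc9ccccc9)c7 | intermediate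
29 | [5,7,3',4'-tetra-O-benzylepicatechin]-(4β→8)-[5,7,3',4'-tetra-O-benzylepicatechin]-(4β→6)-[8-bromo-penta-O-benzylcatechin], upper and middle 3-OH free | O[C@@H]1[C@@H](c2c(OCc9ccccc9)cc(OCc9ccccc9)c3c2O[C@H](c7ccc(OCc9ccccc9)c(OCc9ccccc9)c7)[C@H](O)[C@H]3c4c(OCc9ccccc9)c(Br)c5c(c4OCc9ccccc9)C[C@H](OCc9ccccc9)[C@@H](c7ccc(OCc9ccccc9)c(OCc9ccccc9)c7)O5)c6c(OCc9ccccc9)cc(OCc9ccccc9)cc6O[C@@H]1c7ccc(OCc9ccccc9)c(OCc9ccccc9)c7 | intermediate
30 | 3,4,5-tris(benzyloxy)benzoyl chloride | O=C(Cl)c1cc(OCc2ccccc2)c(OCc2ccccc2)c(OCc2ccccc2)c1 | starting material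
31 | bis[3-O-(3,4,5-tri-O-benzylgalloyl)] ester of 29 (upper and middle units) | O=C(O[C@@H]1[C@@H](c2c(OCc9ccccc9)cc(OCc9ccccc9)c3c2O[C@H](c7ccc(OCc9ccccc9)c(OCc9ccccc9)c7)[C@H](OC(=O)c8cc(OCc9ccccc9)c(OCc9ccccc9)c(OCc9ccccc9)c8)[C@H]3c4c(OCc9ccccc9)c(Br)c5c(c4OCc9ccccc9)C[C@H](OCc9ccccc9)[C@@H](c7ccc(OCc9ccccc9)c(OCc9ccccc9)c7)O5)c6c(OCc9ccccc9)cc(OCc9ccccc9)cc6O[C@@H]1c7ccc(OCc9ccccc9)c(OCc9ccccc9)c7)c8cc(OCc9ccccc9)c(OCc9ccccc9)c(OCc9ccccc9)c8 | intermediate
32 | (−)-epicatechin 3-O-gallate-(4β→8)-(−)-epicatechin 3-O-gallate-(4β→6)-(+)-catechin (CNP0154615.1) | O=C(O[C@@H]1[C@@H](c2c(O)cc(O)c3c2O[C@H](c2ccc(O)c(O)c2)[C@H](OC(=O)c2cc(O)c(O)c(O)c2)[C@H]3c2c(O)cc3c(c2O)C[C@H](O)[C@@H](c2ccc(O)c(O)c2)O3)c2c(O)cc(O)cc2O[C@@H]1c1ccc(O)c(O)c1)c1cc(O)c(O)c(O)c1 | target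

## Step count and least certain steps

Total: 24 steps. Longest linear sequence: 16 steps (steps 1–8 and 17–24, from L-tyrosine). The epicatechin branch (steps 9–11, 15, 16) and the catechin branch (steps 12–16) each join it after five steps.

**Step 20 (key step).** Oxidation may begin at the ring A phenol, or phenoxyl radicals may couple between molecules before the quinone methide forms. Facial selectivity at C2 may also be poor if the chair-like arrangement with the axial C4 aryl group is less dominant than assumed. Equilibration through 26 under mild base would be tried first, since 27 still has the free phenol. The fallback makes the upper interflavan bond by the established cationic coupling and sets out from 19 and 13. 19 is deiodinated (n-BuLi, 2 equiv, THF, −78 °C, then MeOH) to 5,7,3',4'-tetra-O-benzylepicatechin-(4β→6)-8-bromo-penta-O-benzylcatechin F1. 13 is then ionised with catalytic TMSOTf in the presence of excess F1, whose free C8 attacks the C4 cation trans to the 3-hydroxyl. This gives 29 directly, and the route is rejoined at step 23.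

**Step 18.** Poor or reversed facial selectivity at the C4 cation would give the wrong C4 epimer. The cation may also be captured by ring B of its own chain (indane closure), lose the C3 proton to a silyl enol ether, or be attacked by 23 para to its hydroxyl. In the fallback the two aryl groups exchange roles; it sets out from 10, 23 and 20. The bromomagnesium phenoxide of 23 (EtMgBr, toluene/CH2Cl2) adds to 10 through its ortho carbon (Casiraghi hydroxyalkylation) to give the 2-hydroxybenzylic alcohol F2. 20 is deiodinated (n-BuLi, THF, −78 °C, then MeOH) to the C8-unsubstituted silyl ether F3. F2 is then ionised with catalytic TMSOTf in the presence of F3, whose C8 attacks the cation now stabilised by ring A, and the route is rejoined at 24. For a given facial preference this order gives the opposite configuration at C4, so it is the remedy if the nucleophile enters syn to the silyloxy group; it also needs no aryllithium.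

**Step 15.** C6 of 18 is flanked by two benzyloxy groups and deactivated by the bromine. Slow attack could let the cation be consumed by C6 of a second molecule of 14 or by proton loss. The fallback uses a leaving group activated in a different way and sets out from 14. Exchange of the ethoxyethoxy group for 2,6-dimethylbenzenethiol (BF3·OEt2, CH2Cl2, −78 °C) gives the 4β-(2,6-dimethylphenylthio) compound F4, which hard Lewis acids leave alone. Thiophilic activation with AgOTf in the presence of a large excess of 18 then releases the same C4 cation slowly and returns to the route at 19.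

**Step 17.** The hindered, basic aryllithium 21 may take the α-proton of the silyloxy aldehyde (loss of material and erosion of C3), or some bromine–lithium exchange may occur on the catechin unit. The fallback uses an electrophile at the carboxylic acid oxidation level and sets out from 9. i-PrMgCl and N,O-dimethylhydroxylamine hydrochloride (THF, −20 °C) convert 9 into the Weinreb amide F5. 21 adds once to F5, and the ketone F6 is released only on work-up. NaBH4 then reduces F6 to 22; either carbinol epimer serves.

## Further compounds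

F1 | step 20 | 5,7,3',4'-tetra-O-benzylepicatechin-(4β→6)-8-bromo-3,5,7,3',4'-penta-O-benzylcatechin (C8 of the epicatechin unit unsubstituted, its 3-OH free) | c2c(OCc9ccccc9)cc(OCc9ccccc9)c3c2O[C@H](c7ccc(OCc9ccccc9)c(OCc9ccccc9)c7)[C@H](O)[C@H]3c4c(OCc9ccccc9)c(Br)c5c(c4OCc9ccccc9)C[C@H](OCc9ccccc9)[C@@H](c7ccc(OCc9ccccc9)c(OCc9ccccc9)c7)O5
F2 | step 18 | 2-[(2S)-3-[4-(allyloxy)-3-(benzyloxy)phenyl]-2-[(tert-butyldimethylsilyl)oxy]-1-hydroxypropyl]-3,5-bis(benzyloxy)phenol (both carbinol epimers) | CC(C)(C)[Si](C)(C)O[C@@H](Cc7ccc(OCC=C)c(OCc9ccccc9)c7)C(O)c6c(OCc9ccccc9)cc(OCc9ccccc9)cc6O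
F3 | step 18 | 3-O-(tert-butyldimethylsilyl)-5,7,3',4'-tetra-O-benzylepicatechin-(4β→6)-8-bromo-3,5,7,3',4'-penta-O-benzylcatechin (C8 of the epicatechin unit unsubstituted) | c2c(OCc9ccccc9)cc(OCc9ccccc9)c3c2O[C@H](c7ccc(OCc9ccccc9)c(OCc9ccccc9)c7)[C@H](O[Si](C)(C)C(C)(C)C)[C@H]3c4c(OCc9ccccc9)c(Br)c5c(c4OCc9ccccc9)C[C@H](OCc9ccccc9)[C@@H](c7ccc(OCc9ccccc9)c(OCc9ccccc9)c7)O5
F4 | step 15 | 8-iodo-4β-(2,6-dimethylphenylthio)-5,7,3',4'-tetra-O-benzyl-(−)-epicatechin | O[C@@H]1[C@@H](Sc6c(C)cccc6C)c2c(OCc9ccccc9)cc(OCc9ccccc9)c(I)c2O[C@@H]1c7ccc(OCc9ccccc9)c(OCc9ccccc9)c7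
F5 | step 17 | (S)-3-[4-(allyloxy)-3-(benzyloxy)phenyl]-2-[(tert-butyldimethylsilyl)oxy]-N-methoxy-N-methylpropanamide | CC(C)(C)[Si](C)(C)O[C@@H](Cc1ccc(OCC=C)c(OCc2ccccc2)c1)C(=O)N(C)OC
F6 | step 17 | (2S)-3-[4-(allyloxy)-3-(benzyloxy)phenyl]-2-[(tert-butyldimethylsilyl)oxy]-1-(D)propan-1-one (D as in 22) | CC(C)(C)[Si](C)(C)O[C@@H](Cc7ccc(OCC=C)c(OCc9ccccc9)c7)C(=O)c2c(OCc9ccccc9)cc(OCc9ccccc9)c3c2O[C@H](c7ccc(OCc9ccccc9)c(OCc9ccccc9)c7)[C@H](O[Si](C)(C)C(C)(C)C)[C@H]3c4c(OCc9ccccc9)c(Br)c5c(c4OCc9ccccc9)C[C@H](OCc9ccccc9)[C@@H](c7ccc(OCc9ccccc9)c(OCc9ccccc9)c7)O5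
A1 | alternative 1 | perbenzylated 8-bromo trimer bis-gallate (same compound as 31) | O=C(O[C@@H]1[C@@H](c2c(OCc9ccccc9)cc(OCc9ccccc9)c3c2O[C@H](c7ccc(OCc9ccccc9)c(OCc9ccccc9)c7)[C@H](OC(=O)c8cc(OCc9ccccc9)c(OCc9ccccc9)c(OCc9ccccc9)c8)[C@H]3c2c(OCc9ccccc9)c(Br)c3c(c2OCc9ccccc9)C[C@H](OCc9ccccc9)[C@@H](c7ccc(OCc9ccccc9)c(OCc9ccccc9)c7)O3)c2c(OCc9ccccc9)cc(OCc9ccccc9)cc2O[C@@H]1c7ccc(OCc9ccccc9)c(OCc9ccccc9)c7)c8cc(OCc9ccccc9)c(OCc9ccccc9)c(OCc9ccccc9)c8
A2 | alternative 1 | 4β-[2-hydroxy-4,6-bis(benzyloxy)phenyl]-5,7,3',4'-tetra-O-benzylepicatechin 3-O-(3,4,5-tri-O-benzylgallate) | O=C(O[C@@H]1[C@@H](c2c(O)cc(OCc9ccccc9)cc2OCc9ccccc9)c6c(OCc9ccccc9)cc(OCc9ccccc9)cc6O[C@@H]1c7ccc(OCc9ccccc9)c(OCc9ccccc9)c7)c8cc(OCc9ccccc9)c(OCc9ccccc9)c(OCc9ccccc9)c8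
A3 | alternative 1 | 8-bromo-3,5,7,3',4'-penta-O-benzyl-(+)-catechin-6-carbaldehyde | O=Cc2c(OCc9ccccc9)c(Br)c3c(c2OCc9ccccc9)C[C@H](OCc9ccccc9)[C@@H](c7ccc(OCc9ccccc9)c(OCc9ccccc9)c7)O3
A4 | alternative 1 | (Z)-2-[3,4-bis(benzyloxy)phenyl]ethenyl 3,4,5-tris(benzyloxy)benzoate | O=C(O/C=C\c7ccc(OCc9ccccc9)c(OCc9ccccc9)c7)c8cc(OCc9ccccc9)c(OCc9ccccc9)c(OCc9ccccc9)c8
A5 | alternative 2 | 3-O-TBS-5,7,3',4'-tetra-O-benzylepicatechin carrying at C4β a 4-(benzyloxy)-2-hydroxy-6-(triisopropylsilyloxy)phenyl ring | CC(C)(C)[Si](C)(C)O[C@@H]1[C@@H](c2c(O[Si](C(C)C)(C(C)C)C(C)C)cc(OCc9ccccc9)cc2O)c2c(OCc9ccccc9)cc(OCc9ccccc9)cc2O[C@@H]1c7ccc(OCc9ccccc9)c(OCc9ccccc9)c7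
A6 | alternative 2 | 3-O-TBS-5,7,3',4'-tetra-O-benzylepicatechin carrying a (triisopropylsilyloxy)ethynyl group at C4β | CC(C)(C)[Si](C)(C)O[C@@H]1[C@@H](C#CO[Si](C(C)C)(C(C)C)C(C)C)c2c(OCc9ccccc9)cc(OCc9ccccc9)cc2O[C@@H]1c7ccc(OCc9ccccc9)c(OCc9ccccc9)c7
A7 | alternative 2 | 3-(benzyloxy)cyclobut-2-en-1-one | O=C1C=C(OCc2ccccc2)C1
A8 | alternative 3 | protected trimer with complete skeleton, upper and middle 3-O-TBS, lower 3-OH free | CC(C)(C)[Si](C)(C)O[C@@H]1[C@@H](c2c(OCc9ccccc9)cc(OCc9ccccc9)c3c2O[C@H](c7ccc(OCc9ccccc9)c(OCc9ccccc9)c7)[C@H](O[Si](C)(C)C(C)(C)C)[C@H]3c2c(OCc9ccccc9)cc3c(c2OCc9ccccc9)C[C@H](O)[C@@H](c7ccc(OCc9ccccc9)c(OCc9ccccc9)c7)O3)c2c(OCc9ccccc9)cc(OCc9ccccc9)cc2O[C@@H]1c7ccc(OCc9ccccc9)c(OCc9ccccc9)c7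
A9 | alternative 3 | upper–middle bis-TBS dimer carrying at middle C4β a 2,6-bis(benzyloxy)-4-{(R)-[3,4-bis(benzyloxy)phenyl][(S)-oxiran-2-yl]methoxy}phenyl ring | CC(C)(C)[Si](C)(C)O[C@@H]1[C@@H](c2c(OCc9ccccc9)cc(OCc9ccccc9)c3c2O[C@H](c7ccc(OCc9ccccc9)c(OCc9ccccc9)c7)[C@H](O[Si](C)(C)C(C)(C)C)[C@H]3c2c(OCc9ccccc9)cc(O[C@H](c7ccc(OCc9ccccc9)c(OCc9ccccc9)c7)[C@@H]4CO4)cc2OCc9ccccc9)c2c(OCc9ccccc9)cc(OCc9ccccc9)cc2O[C@@H]1c7ccc(OCc9ccccc9)c(OCc9ccccc9)c7
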